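**Strategy.** The furofuran is cut at C2–O3 (ring 1: C1–C2–O3–C4–C5) and at C6–O7 (ring 2: C5–C6–O7–C8–C1). C2 and C6 are each an O-substituted benzylic carbon beside an electron-rich ring, so the pair can be masked as one carbon–carbon bond: C2–C6 of a four-membered ring completed by C1 and C5. Oxidising the only free phenol (guaiacyl ring) with a trivalent-iodine reagent severs this strained bond. The hydroxyls on C4 and C8 then add to C2 and C6, so both tetrahydrofurans and both benzylic stereocentres arise in one operation. The precursor is an all-trans 3,4-diarylcyclobutane-1,2-dimethanol whose (1R,2R) carbons C1 and C5 come from a threitol-tethered [2+2] photocycloaddition of two different cinnamates.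

Key step: step 8

The enantiomer of the tether is chosen so that the induction in step 6 gives (1R,2R) at the ester-bearing ring carbons; the diol is commercial in both hands.

Numbering remark: C1–C8 are the locants of the 3,7-dioxabicyclo[3.3.0]octane and are kept for the same atoms in the cyclobutanes (C1 and C5 carry the CH2O carbons C8 and C4; C2 carries the guaiacyl ring, C6 the trioxygenated ring).

**Step 1**
Reactants: 1 3-hydroxy-4,5-dimethoxybenzaldehyde
Product: 2 3-(benzyloxy)-4,5-dimethoxybenzaldehyde
Conditions: BnBr (1.1 equiv), K2CO3, DMF, 60 °C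
Reagents that add atoms: benzyl bromide, BrCc1ccccc1
Why: Williamson ether synthesis, in which the phenoxide formed with K2CO3 displaces bromide while the aldehyde is inert.

**Step 2**
Reactants: 2 3-(benzyloxy)-4,5-dimethoxybenzaldehyde; 3 malonic acid
Product: 5 (E)-3-[3-(benzyloxy)-4,5-dimethoxyphenyl]prop-2-enoic acid, via arylidenemalonic acid 4 (not isolated)
Conditions: pyridine, piperidine (cat.), 90 °C; then aq. HCl
Reagents that add atoms: none
Why: Knoevenagel condensation in its Doebner modification, where the arylidenemalonic acid loses CO2 in hot pyridine to give the thermodynamically preferred E-cinnamic acid.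

**Step 3**
Reactants: 6 ferulic acid
Product: 7 (E)-3-(4-acetoxy-3-methoxyphenyl)prop-2-enoic acid
Conditions: Ac2O, pyridine, rt; then H2O, dil. HCl
Reagents that add atoms: acetic anhydride, CC(=O)OC(C)=O
Why: O-acetylation of the phenol by nucleophilic acyl substitution (any mixed anhydride at the acid is hydrolysed on work-up), the acetate being chosen because the hydride of step 7 removes it without a separate step.

**Step 4**
Reactants: 5 (E)-3-[3-(benzyloxy)-4,5-dimethoxyphenyl]prop-2-enoic acid; 8 trans-2,2-dimethyl-1,3-dioxolane-4,5-dimethanol (3 equiv), whichever enantiomer leads to the (1R,2R) adduct in step 6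
Product: 9 [trans-5-(hydroxymethyl)-2,2-dimethyl-1,3-dioxolan-4-yl]methyl (E)-3-[3-(benzyloxy)-4,5-dimethoxyphenyl]prop-2-enoate
Conditions: EDC·HCl, DMAP (cat.), CH2Cl2, 0 °C → rt
Reagents that add atoms: none
Why: Steglich esterification, in which the two primary hydroxyls of the C2-symmetric diol are equivalent so only one monoester can form and the excess (recoverable) diol holds back double acylation.

**Step 5**
Reactants: 9 the monoester; 7 (E)-3-(4-acetoxy-3-methoxyphenyl)prop-2-enoic acid
Product: 10 mixed diester of diol 8 carrying the cinnamoyl group of 5 on one CH2O and that of 7 on the other (both E)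
Conditions: EDC·HCl, DMAP (cat.), CH2Cl2, 0 °C → rt
Reagents that add atoms: none
Why: Steglich esterification of the remaining primary alcohol, with only catalytic DMAP at or below room temperature so that the aryl acetate is not transferred.

**Step 6**
Reactants: 10 the mixed diester
Product: 11 ten-membered dilactone of diol 8 with (1R,2R,3S,4S)-4-(4-acetoxy-3-methoxyphenyl)-3-[3-(benzyloxy)-4,5-dimethoxyphenyl]cyclobutane-1,2-dicarboxylic acid (all-trans)
Conditions: hν (350 nm lamps, Pyrex), degassed MeCN, 2 mM, rt
Reagents that add atoms: none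
Why: Intramolecular [2+2] photocycloaddition of a diol-tethered dicinnamate, in which the 1,4-diol tether forces head-to-head union, the crossed (anti) alignment of the two E-cinnamoyl arms favoured by the trans-dioxolane gives the all-trans ring with C1 and C5 trans, and the tether stereocentres select the (1R,2R) pairing of alkene faces (the other trans adduct is a separable diastereomer, and epimers at C2 or C6 are tolerable in principle because those centres are erased in step 8).

**Step 7**
Reactants: 11 the tethered cyclobutane
Product: 12 [(1R,2R,3S,4S)-3-[3-(benzyloxy)-4,5-dimethoxyphenyl]-4-(4-hydroxy-3-methoxyphenyl)cyclobutane-1,2-diyl]dimethanol (all-trans)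
Conditions: LiAlH4, THF, 0 °C → rt; aq. potassium sodium tartrate
Reagents that add atoms: none
Why: Hydride reduction of both lactone esters to primary alcohols with concurrent cleavage of the aryl acetate, which releases the tether and the guaiacyl phenol in one operation and leaves the benzyl ether and the ring stereocentres (already in the stable trans arrangement) untouched.

**Step 8**
Reactants: 12 the cyclobutane diol with free guaiacyl phenol
Product: 14 (1R,2S,5R,6S)-6-[3-(benzyloxy)-4,5-dimethoxyphenyl]-2-(4-hydroxy-3-methoxyphenyl)-3,7-dioxabicyclo[3.3.0]octane, via quinone methide tetrahydrofuran 13 (not isolated)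
Conditions: PhI(OAc)2 (1.05 equiv), (CF3)2CHOH–CH2Cl2 (1:4), 0.01 M, −40 → 0 °C
Reagents that add atoms: none
Why: Proposed new method: ligand exchange of the guaiacyl phenol at trivalent iodine and loss of PhI and acetate remove two electrons, and the strained C2–C6 σ-bond fragments in a push–pull (Grob-type) sense to a p-quinone methide at C2 and a benzylic cation at C6 stabilised by the para-methoxy group, with no radical intermediate that could continue to a full retro-[2+2]. The closest known reaction types are trivalent-iodine phenol oxidations that release quinone methide or phenoxenium electrophiles for intramolecular O-capture, and the oxidative ring opening of 1,2-diarylcyclobutanes and arylcyclopropanes with external oxygen nucleophiles; the new element is capture of both termini by two internal hydroxyls. Ring 2 (C5–C6–O7–C8–C1) should close first by 5-exo-trig attack of O7 on the C6 cation to give 13, and ring 1 (C1–C2–O3–C4–C5) by 5-exo-trig 1,6-addition of O3 to the quinone methide carbon C2, which restores the phenol; the only alternatives (O3 to C6, O7 to C2) would be four-membered. C6 is set trans to the C4 substituent on C5 (2,3-trans tetrahydrofuran from the less hindered cation face), and C2 is set by attack of O3 with the aryl on the convex face of the forming cis-fused bicycle, trans to C8, so both aryls end exo; C1 and C5 are not touched and their trans relation becomes the cis ring fusion. The step needs cleavage of C2–C6 in preference to loss of H from C2 or ipso capture, which ring strain, the cation-stabilising aryl on C6 and the all-trans geometry (no hydroxyl can reach the ipso carbon without a trans-fused or bridged ring) should secure. It also needs oxidation of one phenol only, secured by the benzyl ether on the other ring and by one equivalent of oxidant at low temperature and high dilution.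

**Step 9**
Reactants: 14 the O-benzyl furofuran
Product: 15 (1R,2S,5R,6S)-6-(3-hydroxy-4,5-dimethoxyphenyl)-2-(4-hydroxy-3-methoxyphenyl)-3,7-dioxabicyclo[3.3.0]octane (target)
Conditions: H2 (1 atm), 10% Pd/C, EtOAc, rt, stopped at full conversion of 14
Reagents that add atoms: none
Why: Catalytic hydrogenolysis of an aryl benzyl ether, which is much faster than hydrogenolysis of the dialkyl benzylic C–O bonds of the furofuran in a non-protic solvent at ambient pressure, so the four stereocentres stay as set.

**Compound list**
1 | 3-hydroxy-4,5-dimethoxybenzaldehyde | COc1cc(C=O)cc(O)c1OC | starting material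
2 | 3-(benzyloxy)-4,5-dimethoxybenzaldehyde | COc1cc(C=O)cc(OCc2ccccc2)c1OC | intermediate
3 | malonic acid | OC(=O)CC(=O)O | starting material
4 | 2-[3-(benzyloxy)-4,5-dimethoxybenzylidene]malonic acid | COc1cc(C=C(C(=O)O)C(=O)O)cc(OCc2ccccc2)c1OC | intermediate (not isolated)
5 | (E)-3-[3-(benzyloxy)-4,5-dimethoxyphenyl]prop-2-enoic acid | COc1cc(/C=C/C(=O)O)cc(OCc2ccccc2)c1OC | intermediate
6 | ferulic acid | COc1cc(/C=C/C(=O)O)ccc1O | starting material
7 | (E)-3-(4-acetoxy-3-methoxyphenyl)prop-2-enoic acid | COc1cc(/C=C/C(=O)O)ccc1OC(C)=O | intermediate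
8 | trans-2,2-dimethyl-1,3-dioxolane-4,5-dimethanol (one enantiomer; hand of the tether not drawn here or in 9–11, F5 and F6) | OCC1OC(C)(C)OC1CO | starting material
9 | [trans-5-(hydroxymethyl)-2,2-dimethyl-1,3-dioxolan-4-yl]methyl (E)-3-[3-(benzyloxy)-4,5-dimethoxyphenyl]prop-2-enoate | COc1cc(/C=C/C(=O)OCC2OC(C)(C)OC2CO)cc(OCc2ccccc2)c1OC | intermediate
10 | mixed diester of 8 with acids 5 and 7, trans-dioxolane, both alkenes E | COc1cc(/C=C/C(=O)OCC2OC(C)(C)OC2COC(=O)/C=C/c2ccc(OC(C)=O)c(OC)c2)cc(OCc2ccccc2)c1OC | intermediate
11 | ten-membered dilactone of 8 with (1R,2R,3S,4S)-4-(4-acetoxy-3-methoxyphenyl)-3-[3-(benzyloxy)-4,5-dimethoxyphenyl]cyclobutane-1,2-dicarboxylic acid, all-trans | O=C3[C@@H]1[C@@H](c2ccc(OC(C)=O)c(OC)c2)[C@H](c2cc(OCc4ccccc4)c(OC)c(OC)c2)[C@H]1C(=O)OCC2OC(C)(C)OC2CO3 | intermediate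
12 | [(1R,2R,3S,4S)-3-[3-(benzyloxy)-4,5-dimethoxyphenyl]-4-(4-hydroxy-3-methoxyphenyl)cyclobutane-1,2-diyl]dimethanol, all-trans | OC[C@@H]1[C@@H](c2ccc(O)c(OC)c2)[C@H](c2cc(OCc3ccccc3)c(OC)c(OC)c2)[C@H]1CO | intermediate (key-step precursor)
13 | 4-{[(3R,4R,5S)-5-[3-(benzyloxy)-4,5-dimethoxyphenyl]-4-(hydroxymethyl)oxolan-3-yl]methylidene}-2-methoxycyclohexa-2,5-dien-1-one (2,3-trans, 3,4-cis oxolane; exocyclic alkene geometry not defined) | COC1=CC(=C[C@H]2CO[C@H](c3cc(OCc4ccccc4)c(OC)c(OC)c3)[C@H]2CO)C=CC1=O | intermediate (not isolated)
14 | (1R,2S,5R,6S)-6-[3-(benzyloxy)-4,5-dimethoxyphenyl]-2-(4-hydroxy-3-methoxyphenyl)-3,7-dioxabicyclo[3.3.0]octane, both aryls exo | COc1cc([C@H]2OC[C@H]3[C@@H]2CO[C@@H]3c2cc(OCc3ccccc3)c(OC)c(OC)c2)ccc1O | intermediate (key-step product)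
15 | (1R,2S,5R,6S)-6-(3-hydroxy-4,5-dimethoxyphenyl)-2-(4-hydroxy-3-methoxyphenyl)-3,7-dioxabicyclo[3.3.0]octane, both aryls exo | COc1cc([C@H]2OC[C@H]3[C@@H]2CO[C@@H]3c2cc(O)c(OC)c(OC)c2)ccc1O | target

**Step count.** Total: 9 steps. Longest linear sequence: 8 steps (1, 2, 4, 5, 6, 7, 8, 9 from aldehyde 1); step 3 is a one-step side branch.

**Steps most likely to fail**

1. Step 8 (the step that carries the new-method label). The ring-opened bis-electrophile may be consumed by elimination, aryl attack or unselective closure before both hydroxyls capture it, or the phenolic product may be oxidised further. The fallback uses known chemistry only, sets out from 12 and returns at 14, and takes the two ring closures out of the oxidation.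
   - 12 is peracetylated (Ac2O, pyridine) to the triacetate F1.
   - Pyrrolidine (CH2Cl2, 0 °C) removes the aryl acetate alone to give the phenol diacetate F2.
   - PhI(OAc)2 in (CF3)2CHOH containing methanol opens the cyclobutane with capture of both benzylic carbons by the external alcohol (the established mode of phenolic diarylcyclobutane opening), giving the bis(methyl ether) diacetate F3 as a mixture at C2 and C6.
   - K2CO3 in MeOH frees the diol F4.
   - Camphorsulfonic acid in CH2Cl2 ionises both benzylic ethers reversibly and closes the two rings, the classical acid cyclisation of 1,4-diaryl-2,3-bis(hydroxymethyl)butane-1,4-diol derivatives. This should deliver 14, with any C2 or C6 epimer separated and returned to the same acid treatment.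

2. Step 6. Parallel (syn) stacking in the directly excited state would lead to the cis-diester adduct, which cannot give a cis-fused bicycle, and face discrimination by the tether may be weak. The fallback sets out from 10 and returns at 11 with no new compound. Direct excitation and template induction are given up as the sources of the trans ring and of the absolute configuration. Instead, 10 is irradiated at 450 nm with [Ir(dF(CF3)ppy)2(dtbbpy)]PF6 (1 mol %) in degassed MeCN (5 mM), so that triplet energy transfer gives a stepwise 1,4-biradical that should close to the most stable trans-diester ring whatever the alkene geometry. The (1R,2R) adduct 11 is then separated by chromatography from its (1S,2S) diastereomer, the chiral tether making the two diastereomeric.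

3. Step 9. Hydrogenolysis may continue into the benzylic C2–O3 and C6–O7 bonds of the electron-rich furofuran. The fallback sets out from 11 and returns at 15, moving the hydrogenolysis to a stage without benzylic C–O bonds.
   - 11 is debenzylated (H2, Pd/C, EtOAc) to the phenol F5.
   - i-Pr3SiCl and imidazole in DMF give the silyl ether F6.
   - i-Bu2AlH (CH2Cl2, −78 → 0 °C) releases the tether and the aryl acetate to give the silyl-protected cyclobutane diol F7.
   - The oxidative ring opening of step 8 gives the silyl furofuran F8.
   - Bu4NF buffered with AcOH in THF gives 15 without any reductive step.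

**Further compounds**
F1 | step 8 | triacetate of 12 (both CH2OAc, guaiacyl OAc), all-trans (1R,2R,3S,4S) | CC(=O)OC[C@@H]1[C@@H](c2ccc(OC(C)=O)c(OC)c2)[C@H](c2cc(OCc3ccccc3)c(OC)c(OC)c2)[C@H]1COC(C)=O
F2 | step 8 | diacetate of 12 with free guaiacyl phenol | CC(=O)OC[C@@H]1[C@@H](c2ccc(O)c(OC)c2)[C@H](c2cc(OCc3ccccc3)c(OC)c(OC)c2)[C@H]1COC(C)=O
F3 | step 8 | (2R,3R)-2-[[3-(benzyloxy)-4,5-dimethoxyphenyl](methoxy)methyl]-3-[(4-hydroxy-3-methoxyphenyl)(methoxy)methyl]butane-1,4-diyl diacetate, benzylic centres undefined | COC(c1ccc(O)c(OC)c1)[C@@H](COC(C)=O)[C@H](COC(C)=O)C(OC)c1cc(OCc2ccccc2)c(OC)c(OC)c1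
F4 | step 8 | (2R,3R)-2-[[3-(benzyloxy)-4,5-dimethoxyphenyl](methoxy)methyl]-3-[(4-hydroxy-3-methoxyphenyl)(methoxy)methyl]butane-1,4-diol, benzylic centres undefined | COC(c1ccc(O)c(OC)c1)[C@@H](CO)[C@H](CO)C(OC)c1cc(OCc2ccccc2)c(OC)c(OC)c1
F0 | step 6 | none | none
F5 | step 9 | debenzylated analogue of 11 (free 3-hydroxy-4,5-dimethoxyphenyl, guaiacyl OAc) | O=C3[C@@H]1[C@@H](c2ccc(OC(C)=O)c(OC)c2)[C@H](c2cc(O)c(OC)c(OC)c2)[C@H]1C(=O)OCC2OC(C)(C)OC2CO3
F6 | step 9 | triisopropylsilyl ether of F5 | O=C3[C@@H]1[C@@H](c2ccc(OC(C)=O)c(OC)c2)[C@H](c2cc(O[Si](C(C)C)(C(C)C)C(C)C)c(OC)c(OC)c2)[C@H]1C(=O)OCC2OC(C)(C)OC2CO3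
F7 | step 9 | analogue of 12 with a triisopropylsilyloxy group in place of benzyloxy | OC[C@@H]1[C@@H](c2ccc(O)c(OC)c2)[C@H](c2cc(O[Si](C(C)C)(C(C)C)C(C)C)c(OC)c(OC)c2)[C@H]1CO
F8 | step 9 | analogue of 14 with a triisopropylsilyloxy group in place of benzyloxy | COc1cc([C@H]2OC[C@H]3[C@@H]2CO[C@@H]3c2cc(O[Si](C(C)C)(C(C)C)C(C)C)c(OC)c(OC)c2)ccc1O
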